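I followed one molecule of E.

| setting | alpha | delta | gamma | flask |
|---|---|---|---|---|
| D | 11 mM | 11 mM | 5.5 mM | 11 mM |
| E | 11 mM | 44 mM | 22 mM | 22.0 mM |
| remark | run made earlier | run made earlier | run made earlier |  |
| time |  |  |  | 50 min |

- alpha (time / min: D / %, J / %): 15.0: 11, 87; 30.0: 6, 90; 50.0: 4, 89; 60.0: 7, 88
- delta (time / min: D / %, J / %): 8.00: 2, 74; 20.0: 0, 47; 40.0: 2, 4; 60.0: 0, 1
- gamma (time / min: D / %, J / %): 15.0: 0, 55; 30.0: 0, 22; 50.0: 2, 0; 60.0: 0, 0

(each reading ± 1.5 percentage points)

- the D standing at 50 min, as a percentage of the D charged
- the J standing at 50 min, as a percentage of the D charged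
- the Q standing at 50 min, as a percentage of the D charged
- the Z standing at 50 min, as a percentage of the D charged

- a reading or a percentage of J counts all its forms, free or not

Its first fork was D. In alpha, charged with equal D and E, J still read 88% at 60.0 min, so I took one E per D and saw the later loss of J as the work of E left over. I counted spare E as a fraction of the D charged: the charge ratio less one at the start, and afterwards less whatever J had been lost, one for one.

At its second fork, I assumed, a spare E took a J at a steady chance per minute. I call the reciprocal of that chance the life of spare E, a pseudo-first-order life. Gamma's readings gave 108 min and delta's gave 116 min, so I took 112 min.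

The flask is then two times, this life and 50 min. Their ratio gives each spare E a chance of 36.0% of having taken a J. Spare E starts at 1.00 of the D charged, so I expected J at 64.0%. The runs read neither Q nor Z, so I left the lost part unsplit.

The forecast gave D 0.5%, J 60%, Q 34% and Z 5%, saying of the last two that “the split is a guess”.

At 50 min the flask held D 0%, J 59.4%, Q 0% and Z 40.6%, so my J stood 4.6 percentage points high and the lost part stood as Z.

D + E → J (k = 1.40 L mol⁻¹ s⁻¹); D + E → Q (k = 0.0460 L mol⁻¹ s⁻¹); E + J → Z (k = 0.380 L mol⁻¹ s⁻¹); E + Q → Z (k = 0.630 L mol⁻¹ s⁻¹); L ⇌ J, rate k5*(cs5 - [J]) while solid is left; crystals form when [J] > cs5 (solubility = 0.410 mM, k = 0.330 s⁻¹) At the start the flask's D went into J 30 times as fast as into Q, and net turnover to Q came to 3.18% of the D charged by that time. A neighbour flask charged with 88 mM of E had spare E of 7.00, and this times the same chance gave 2.52 of the D charged, more than the whole charge of D; that flask held J 0% and Z 100%.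

(The runs stem from a simulated flask from invented constants, and the scatter is random.)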